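**Plan**

1. Retrosynthetic cuts, in order: (a) one acetate C–O, since the target is the mono-acetate of a meso diacetate; (b) the chain bond C6′–C7′ (chain numbered from the ketone carbon C1′) by crossed Kolbe coupling of octanoic acid with a ring-bearing 7-oxoheptanoic acid; (c) that acid's C1′=O and CO2H, from ozonolysis of a cyclohept-1-enyl group on ring carbon C1; (d) C1–OH by a singlet-oxygen ene reaction; (e) C2–O and C5–O by singlet-oxygen cycloaddition to a fulvene; (f) the fulvene C=C from cyclopentadiene and cycloheptanone.
2. Enabling feature: the acyl chain is unbranched and unfunctionalised from C2′ to C13′, so C6′ and C7′ can each be a plain primary radical. C6′ lies five CH2 from the C1′ ketone, so C1′–C6′ plus the carbon lost as CO2 are the seven carbons of cycloheptanone, a temporary ring hung on C1. The cyclopent-3-ene ring with oxygen on C2, C1 and C5 is meso while C2–O and C5–O carry the same group.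
3. Forward order: the five-membered ring is bought as cyclopentadiene and never rebuilt; the seven-membered ring is attached (step 1), opened (step 5), and its last carbon expelled when the heptyl chain is joined (step 6).
4. Stereochemistry: the cis C2/C5 oxygens come from the suprafacial 1O2 [4+2] addition; C1–OH trans to both comes from 1O2 attack anti to the two acetoxy groups; absolute configuration comes from lipase hydrolysis of one enantiotopic acetate in the last step. Every intermediate before that is achiral or meso.

Key step: step 6

Remark: cyclopentadiene is treated as a purchased material, cracked from its commercial dimer just before use.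
Remark: which enantiotopic acetate the lipase removes is predicted from the empirical active-site model for lipases with secondary alcohols and must be confirmed by screening. Ring atoms are numbered C1 (quaternary), C2 (free OH in the target), C3=C4, C5 (OAc).

**Route**

Step 1
Reactants: 1 cyclopenta-1,3-diene; 2 cycloheptanone
Product: 3 5-cycloheptylidenecyclopenta-1,3-diene (6,6-hexamethylenefulvene)
Conditions: pyrrolidine (1.5 equiv), MeOH, 0 °C → rt; AcOH quench
Reagents that add atoms: none
Why: Amine-mediated fulvene condensation (Thiele-type, via the iminium ion of the ketone and cyclopentadienide), well known for cyclic ketones; no stereocentre is formed.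

Step 2
Reactants: 3 5-cycloheptylidenecyclopenta-1,3-diene
Product: 5 (1R,3S)-2-cycloheptylidenecyclopent-4-ene-1,3-diol (meso cis-diol), via fulvene endoperoxide 4 (not isolated)
Conditions: O2, hν, rose bengal, CH2Cl2/MeOH, −78 °C, until the yellow colour fades; then thiourea, −78 → 0 °C
Reagents that add atoms: oxygen, O=O
Why: [4+2] cycloaddition of singlet oxygen to the s-cis ring diene (the known behaviour of 6,6-dialkylfulvenes) makes both C–O bonds on one face, and thiourea cleaves only the O–O bond of the labile endoperoxide at low temperature, so the two hydroxyls should be cis by construction; stopping at the colour end point spares the exocyclic alkene.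

Step 3
Reactants: 5 (1R,3S)-2-cycloheptylidenecyclopent-4-ene-1,3-diol
Product: 6 (1R,3S)-2-cycloheptylidenecyclopent-4-ene-1,3-diyl diacetate (meso)
Conditions: Ac2O, pyridine, DMAP (cat.), CH2Cl2, 0 °C → rt
Reagents that add atoms: acetic anhydride, CC(=O)OC(C)=O
Why: Standard acylation that leaves both stereocentres untouched; the acetates (one of which stays in the target) remove the hydroxyl-directing effect that would steer singlet oxygen to the wrong face in step 4.

Step 4
Reactants: 6 (1R,3S)-2-cycloheptylidenecyclopent-4-ene-1,3-diyl diacetate
Product: 8 (1R,2r,3S)-2-(cyclohept-1-en-1-yl)-2-hydroxycyclopent-4-ene-1,3-diyl diacetate (meso; tertiary OH trans to both OAc), via allylic hydroperoxide 7 (not isolated)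
Conditions: O2, hν, TPP (cat.), CH2Cl2, 0 °C; then PPh3, 0 °C
Reagents that add atoms: oxygen, O=O
Why: Schenck ene reaction at the only electron-rich alkene (tetrasubstituted, exocyclic): 1O2 should approach anti to the two cis acetoxy groups, bond to ring carbon C1 and abstract an allylic H from a cycloheptane CH2 (H geminal to acetoxy is reluctant; cycloheptylidene ring H is readily abstracted), shifting the double bond into the seven-membered ring; PPh3 reduces OOH to OH with retention, so the C1 configuration is set by substrate control.

Step 5
Reactants: 8 (1R,2r,3S)-2-(cyclohept-1-en-1-yl)-2-hydroxycyclopent-4-ene-1,3-diyl diacetate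
Product: 10 7-[(1r,2R,5S)-2,5-diacetoxy-1-hydroxycyclopent-3-en-1-yl]-7-oxoheptanoic acid (meso), via keto aldehyde 9 (not isolated)
Conditions: O3 (1.05 equiv, metered), MeCN/H2O 9:1, 0 °C; N2 purge; then NaClO2, NaH2PO4, 0 °C → rt
Reagents that add atoms: ozone, [O-][O+]=O; water, O; sodium chlorite, [Na+].[O-]Cl=O
Why: Ozone should react first at the trisubstituted cycloheptene C=C, the cyclopentene C=C being deactivated by two allylic acetoxy groups; in wet MeCN the carbonyl oxide is hydrated to the keto aldehyde plus H2O2, and chlorite (Pinnick-type oxidation with that H2O2 as hypochlorite scavenger) gives the acid, unmasking the C1′ ketone and the CO2H six carbons away without touching a stereocentre.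

Step 6
Reactants: 10 7-[(1r,2R,5S)-2,5-diacetoxy-1-hydroxycyclopent-3-en-1-yl]-7-oxoheptanoic acid; 11 octanoic acid
Product: 12 (1R,2r,3S)-2-hydroxy-2-tridecanoylcyclopent-4-ene-1,3-diyl diacetate (meso)
Conditions: 11 (8 equiv), KOH (5 mol% of total CO2H), MeOH, Pt anode/Pt cathode, undivided cell, ca. 150 mA cm−2, 35–40 °C, stopped while still weakly acidic
Reagents that add atoms: none
Why: Crossed Kolbe electrolysis: both carboxylates are oxidised at the platinum anode to acyloxy radicals that lose CO2, and the two primary alkyl radicals (heptyl from 11, the 6-oxo-6-(cyclopentenyl)hexyl radical from 10) combine in the anode layer to form the CH2–CH2 bond C6′–C7′. The closest known reaction type is the mixed Kolbe coupling of oxo- or acyloxy-alkanoic acids with fatty acids. No ring is closed and no stereocentre is formed or disturbed, so the meso core passes through unchanged. The step needs hetero- over homo-coupling and radical coupling over further oxidation to cations: the eightfold excess of cheap 11 should make nearly every radical from 10 meet a heptyl radical (tetradecane is removed on silica), and both radicals are primary with no α- or β-heteroatom, the case in which high current density on smooth Pt in weakly acidic methanol favours coupling over Hofer–Moest products. The core should tolerate the conditions because the carboxylate layer on the anode shields the non-conjugated, acetoxy-deactivated ring alkene and the tertiary alcohol, the ketone is five carbons from the radical centre, and the bulk solution stays acidic enough to prevent acetate methanolysis.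

Step 7
Reactants: 12 (1R,2r,3S)-2-hydroxy-2-tridecanoylcyclopent-4-ene-1,3-diyl diacetate
Product: 13 (1S,4R,5S)-4,5-dihydroxy-5-tridecanoylcyclopent-2-en-1-yl acetate (target)
Conditions: Novozym 435 (immobilised lipase B from Candida antarctica), pH 7 phosphate buffer/MTBE, 25 °C, pH-stat, stopped at 1.0 equiv of acid released
Reagents that add atoms: none
Why: Hydrolase desymmetrisation of a meso diacetate, as for cis-3,5-diacetoxycyclopentene: the lipase is expected to hydrolyse the acetate on the R-configured carbinol carbon (large group = the quaternary ring carbon, medium = the vinyl CH) and leave the acetate on the S centre, which fixes the absolute configuration of all three stereocentres; the mono-acetate should be a poor substrate for a second hydrolysis.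

**Compound list**

1 | cyclopenta-1,3-diene | C1C=CC=C1 | starting material
2 | cycloheptanone | O=C1CCCCCC1 | starting material
3 | 5-cycloheptylidenecyclopenta-1,3-diene | C1=CC(C=C1)=C2CCCCCC2 | intermediate
4 | (1R,4S)-7-cycloheptylidene-2,3-dioxabicyclo[2.2.1]hept-5-ene (meso endoperoxide) | O2[C@H]1C=C[C@@H](O2)C1=C3CCCCCC3 | intermediate
5 | (1R,3S)-2-cycloheptylidenecyclopent-4-ene-1,3-diol (meso, OH groups cis) | O[C@H]1C=C[C@@H](O)C1=C2CCCCCC2 | intermediate
6 | (1R,3S)-2-cycloheptylidenecyclopent-4-ene-1,3-diyl diacetate (meso) | CC(=O)O[C@H]1C=C[C@@H](OC(C)=O)C1=C2CCCCCC2 | intermediate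
7 | (1R,2r,3S)-2-(cyclohept-1-en-1-yl)-2-hydroperoxycyclopent-4-ene-1,3-diyl diacetate (meso; OOH trans to both OAc) | C1(=CCCCCC1)[C@]2(OO)[C@H](OC(C)=O)C=C[C@@H]2OC(C)=O | intermediate
8 | (1R,2r,3S)-2-(cyclohept-1-en-1-yl)-2-hydroxycyclopent-4-ene-1,3-diyl diacetate (meso; OH trans to both OAc) | C1(=CCCCCC1)[C@]2(O)[C@H](OC(C)=O)C=C[C@@H]2OC(C)=O | intermediate
9 | (1R,2r,3S)-2-hydroxy-2-(7-oxoheptanoyl)cyclopent-4-ene-1,3-diyl diacetate (meso keto aldehyde) | O=CCCCCCC(=O)[C@]1(O)[C@H](OC(C)=O)C=C[C@@H]1OC(C)=O | intermediate
10 | 7-[(1r,2R,5S)-2,5-diacetoxy-1-hydroxycyclopent-3-en-1-yl]-7-oxoheptanoic acid (meso) | OC(=O)CCCCCC(=O)[C@]1(O)[C@H](OC(C)=O)C=C[C@@H]1OC(C)=O | intermediate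
11 | octanoic acid | CCCCCCCC(=O)O | starting material
12 | (1R,2r,3S)-2-hydroxy-2-tridecanoylcyclopent-4-ene-1,3-diyl diacetate (meso) | CCCCCCCCCCCCC(=O)[C@]1(O)[C@H](OC(C)=O)C=C[C@@H]1OC(C)=O | intermediate
13 | (1S,4R,5S)-4,5-dihydroxy-5-tridecanoylcyclopent-2-en-1-yl acetate | CCCCCCCCCCCCC(=O)[C@]1(O)[C@H](O)C=C[C@@H]1OC(C)=O | target

**Count and risks**

Total steps: 7. Longest linear sequence: 7 steps (1 and 2 to 13); 11 enters at step 6.

Step 4. What may go wrong: singlet oxygen may abstract hydrogen from the acetoxy-bearing ring carbons instead of the cycloheptane CH2 groups, or add to the acetoxy face, or react too slowly with an alkene deactivated by two allylic acetates. Any of these would misplace or mis-orient the new C–O bond. Fallback, from 6: the exocyclic alkene is epoxidised with mCPBA/NaHCO3 (CH2Cl2, 0 °C) anti to the acetoxy groups to give the dispiro epoxide F1. TMSOTf/2,6-lutidine (CH2Cl2, −78 °C) then opens the C–O bond at the cycloheptane carbon (the ring carbon C1 is deactivated by two β-acetoxy groups) with loss of a neighbouring ring proton, giving the allylic trimethylsilyl ether F2. AcOH/THF/H2O removes the silyl group and the route is rejoined at 8.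

Step 6. What may go wrong: statistical homocoupling of the ring-bearing radical, over-oxidation of the radicals to cations (ethers, alkenes), anode passivation, or methanolysis of the acetates near the cathode. Fallback, from 10 and 11: 11 is converted with 50% H2O2/MeSO3H into peroxyoctanoic acid F3, and DCC coupling of 10 with F3 (Et2O/CH2Cl2, −10 °C) gives the unsymmetrical diacyl peroxide F4. Photolysis of F4 (254 nm) as a neat film at −60 °C expels two CO2, and the geminate radical pair should recombine in the cage to the cross product only, rejoining the route at 12.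

Step 7. What may go wrong: hydrolysis of the wrong enantiotopic acetate, poor discrimination, or very slow turnover next to the quaternary carbon. Fallback, from 12: both acetates are removed by methanolysis (K2CO3 cat., MeOH, 0 °C) to give the meso triol F5. One enantiotopic secondary hydroxyl is then acetylated with Ac2O/Et3N under a chiral nucleophilic catalyst of the planar-chiral DMAP type (tert-amyl alcohol, 0 °C); the catalyst antipode selects the sense and the tertiary OH should stay free, so the route arrives directly at 13.

**Further compounds**

F1 | step 4 | epoxide of 6 across the exocyclic C=C, dispiro[cycloheptane-1,2′-oxirane-3′,1″-cyclopent[3]ene]-2″,5″-diyl diacetate, oxirane O trans to both OAc (meso) | C1CCCCCC13O[C@]32[C@H](OC(C)=O)C=C[C@@H]2OC(C)=O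
F2 | step 4 | (1R,2r,3S)-2-(cyclohept-1-en-1-yl)-2-(trimethylsilyloxy)cyclopent-4-ene-1,3-diyl diacetate | C1(=CCCCCC1)[C@]2(O[Si](C)(C)C)[C@H](OC(C)=O)C=C[C@@H]2OC(C)=O
F3 | step 6 | peroxyoctanoic acid | CCCCCCCC(=O)OO
F4 | step 6 | octanoyl 7-[(1r,2R,5S)-2,5-diacetoxy-1-hydroxycyclopent-3-en-1-yl]-7-oxoheptanoyl peroxide | CCCCCCCC(=O)OOC(=O)CCCCCC(=O)[C@]1(O)[C@H](OC(C)=O)C=C[C@@H]1OC(C)=O
F5 | step 7 | 1-[(1r,2R,5S)-1,2,5-trihydroxycyclopent-3-en-1-yl]tridecan-1-one (meso triol) | CCCCCCCCCCCCC(=O)[C@]1(O)[C@H](O)C=C[C@@H]1O
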